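At early times the reagent goes both to the starting material with its tautomer and to homo dimer, and you want what that split leaves in each flask.

common to all: starting material 2.0 mM; time 40 s

| flask | reagent |
|---|---|
| maple | 1.00 mM |
| cedar | 2.00 mM |

    reagent + tautomer → target (k1 = 284 L mol⁻¹ s⁻¹)
    starting material ⇌ tautomer (K2 = 0.0105, k2 = 0.214 s⁻¹)
    starting material + reagent → isomer of the product A (k3 = 109 L mol⁻¹ s⁻¹)
    reagent + target ⇌ idle adduct, settled at all times (K4 = 820 L mol⁻¹)
    2 reagent → homo dimer (k5 = 37.5 L mol⁻¹ s⁻¹)
    target ⇌ isomer of the product B (K6 = 2.1, k6 = 0.132 s⁻¹)

* which of these there is most of at the end, counted by the starting material in it, maple (tautomer / isomer of the product B / isomer of the product A / starting material / target)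
* which of these there is most of at the end, counted by the starting material in it, cedar (tautomer / isomer of the product B / isomer of the product A / starting material / target)
* final amount of the leader among these, as a percentage of the starting material charged, in maple
* final amount of the leader among these, as a percentage of the starting material charged, in cedar

- for target the idle adduct is counted in
- a doubled species enters its step squared and goes two at a time
- run time (maple): 40 s

Take the exchange of starting material and tautomer as settled, because in maple its relaxation half-life of 0.0337 s, both ways together, is far shorter than the 2.4 s half-life of tautomer by step 1 with reagent as charged. Tautomer then stands at a fixed 0.0105 of the starting material, and the pair takes up reagent with one effective constant, 112 L mol⁻¹ s⁻¹. Divide the doubled dimer constant by this and you have the waste number, the reagent lost to homo dimer per reagent spent on starting material at equal concentrations: 0.670. At other concentrations, multiply it by reagent over starting material.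

My first way freezes that ratio at its start. In maple, the share of reagent reaching starting material is 0.749, which leaves 62.5% of the pair. My second way lets the ratio move and integrates to zero reagent. With r as the charged ratio of reagent to starting material and w as the waste number, the fraction of the pair left is one minus (one minus w) times r, raised to the power one over (one minus w). For maple this gives 57.9%. The two ways part by 4.6 percentage points, and the first one cheats: maple starts with less reagent than starting material, so reagent is the limiting reagent here, its ratio to starting material falls as the run goes on, and the frozen waste is charged too long.

I commit to the second way. In maple, starting material ends near 57.3%, ahead of isomer of the product A at 41.0%, and the 6.4 s half-life of starting material by step 3, with reagent as charged, is short against the 40 s run. Reckoned to zero reagent, cedar keeps 29.7% of the pair, so isomer of the product A leads with 68.4%, though that figure belongs to zero reagent and not to a given time.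

The forecast names starting material for maple at 57.7% (range 55.5% to 60%) and isomer of the product A for cedar at 67.7% (range 65% to 70.5%). It reads cedar at the end of the run, with “about 0.02 mM reagent left”. My own two figures differ from these: 57.3% for maple and 68.4% for cedar.

The simulation gives starting material in maple at 57.5% and isomer of the product A in cedar at 67.2%. The waste number puts reagent use on the pair at 2.99 times its use on homo dimer at the start of maple. At 3.12 s in maple, the reagent used in making isomer of the product A reads 4.9 times that lost to homo dimer. For the neighbour of maple charged with 5.0 mM of starting material, the same formula gives 80.5% of starting material, and that flask ends with 80.5%.

Its constants were set for the occasion; what happens was integrated by code.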